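**Retrosynthetic overview**

1. Agastinol ⇒ (−)-lariciresinol + 4-hydroxybenzoic acid: the ester C–O bond is made last, on the unprotected triphenol, by Mitsunobu esterification.
2. (−)-Lariciresinol ⇒ (+)-secoisolariciresinol: key step, the tetrahydrofuran C2–O bond is made from a benzylic C–H bond (dehydrogenative cycloetherification through a p-quinone methide); it closes the ring and sets the third stereocentre.
3. (+)-Secoisolariciresinol ⇒ C2-symmetric (S,S)-bis(acyloxazolidinone) ⇒ two molecules of one N-(3-arylpropanoyl)oxazolidinone: oxidative enolate homocoupling sets both carbon stereocentres at once.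
4. That imide ⇒ dihydroferulic acid, pivaloyl chloride and (R)-4-benzyl-2-oxazolidinone.
5. Rings: the three benzene rings are bought; the tetrahydrofuran is the only ring formed (step 4).

Assumption: the target is taken exactly as drawn, (2R,3S,4S) at the tetrahydrofuran, i.e. the 9-O-(4-hydroxybenzoate) of (−)-lariciresinol, and dihydroferulic acid is bought (it is also one hydrogenation away from ferulic acid).

**Route**

Step 1
Reactants: 1 3-(4-hydroxy-3-methoxyphenyl)propanoic acid (dihydroferulic acid); 2 pivaloyl chloride; 3 (R)-4-benzyl-2-oxazolidinone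
Product: 5 (R)-4-benzyl-3-[3-(3-methoxy-4-pivaloyloxyphenyl)propanoyl]oxazolidin-2-one, via mixed pivalic anhydride 4 (not isolated)
Conditions: PivCl (2.2 equiv), Et3N (3.5 equiv), THF, −20 → 0 °C; then LiCl (1.1 equiv), 3 (1.0 equiv), 0 °C → rt
Reagents that add atoms: pivaloyl chloride (2), CC(C)(C)C(=O)Cl; (R)-4-benzyl-2-oxazolidinone (3), O=C1N[C@H](Cc2ccccc2)CO1
Why: Mixed-anhydride N-acylation of the oxazolidinone (one-pot LiCl/Et3N protocol): pivaloyl chloride turns the acid into anhydride 4 and at the same time caps the phenol as a pivalate, the auxiliary nitrogen then attacks the unhindered acyl carbon of 4; no stereocentre is formed.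

Step 2
Reactants: 5 (R)-4-benzyl-3-[3-(3-methoxy-4-pivaloyloxyphenyl)propanoyl]oxazolidin-2-one (two molecules)
Product: 7 (2S,3S)-2,3-bis(3-methoxy-4-pivaloyloxybenzyl)-1,4-bis[(R)-4-benzyl-2-oxooxazolidin-3-yl]butane-1,4-dione, via lithium Z-enolate 6 (not isolated)
Conditions: LiN(iPr)2 (1.1 equiv), THF, −78 °C; then TiCl4 (1.1 equiv), −78 °C → rt
Reagents that add atoms: none
Why: Auxiliary-controlled oxidative enolate homocoupling: the chelated Z-enolate 6 is oxidised by tetravalent titanium (one electron each, leaving trivalent titanium) and the two α-carbons join on the enolate face opposite the auxiliary benzyl group, which with the (R)-oxazolidinone makes both new centres S (the C2-symmetric like-dimer); the aryl pivalates have no acidic hydrogen and are inert to the hindered amide base at −78 °C.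

Step 3
Reactants: 7 (2S,3S)-bis-imide dimer
Product: 8 (+)-secoisolariciresinol, (2S,3S)-2,3-bis(4-hydroxy-3-methoxybenzyl)butane-1,4-diol
Conditions: LiAlH4 (6 equiv), THF, 0 °C → rt; aq. HCl work-up
Reagents that add atoms: none
Why: Exhaustive hydride reduction: LiAlH4 cleaves both N-acyloxazolidinones reductively to the primary alcohols (auxiliary 3 is released and can be recovered) and reduces both aryl pivalates to the free phenols in the same flask; the two stereocentres are not touched.

Step 4
Reactants: 8 (+)-secoisolariciresinol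
Product: 10 (−)-lariciresinol, 4-[(2R,3S,4S)-4-(4-hydroxy-3-methoxybenzyl)-3-(hydroxymethyl)tetrahydrofuran-2-yl]-2-methoxyphenol, via p-quinone methide 9 (not isolated)
Conditions: p-chloranil (0.75 equiv), tetrachlorohydroquinone (0.25 equiv), 2,6-lutidine (1.0 equiv), anhydrous MeCN–THF (4:1), 45 °C, dark, Ar; stopped at ca. 60% conversion (HPLC), 8 recovered and recycled
Reagents that add atoms: none
Why: Proposed new method: a redox-buffered quinone dehydrogenation in which p-chloranil, held near the potential of the alkylphenol/quinone-methide couple by its own hydroquinone and kept acid-free by 2,6-lutidine, removes the benzylic hydrogen pair of one free 4-alkylguaiacol ring (the two rings of 8 are homotopic, so either gives the same product) to give p-quinone methide 9, which is closed at once by the δ-hydroxyl in a 5-exo oxa-1,6-addition through an envelope with the quinoid ring anti to the neighbouring CH2OH branch, setting C2 as R (2,3-trans) while C3 and C4 are carried over from 8; the buffer is meant to hand the hydrogen back to any quinone methide that has no hydroxyl within reach (over-oxidation at C2–H of 10) instead of letting it decay; the closest known reactions are stoichiometric DDQ benzylic oxidation–etherification of alkoxyarenes and the flavoenzyme (vanillyl alcohol oxidase type) dehydrogenation of 4-alkylphenols.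

Step 5
Reactants: 10 (−)-lariciresinol; 11 4-hydroxybenzoic acid
Product: 12 agastinol, [(2R,3S,4S)-2-(4-hydroxy-3-methoxyphenyl)-4-(4-hydroxy-3-methoxybenzyl)tetrahydrofuran-3-yl]methyl 4-hydroxybenzoate
Conditions: 11 (1.2 equiv), PPh3 (1.3 equiv), DIAD (1.3 equiv), THF, 0 °C → rt
Reagents that add atoms: 4-hydroxybenzoic acid (11), O=C(O)c1ccc(O)cc1
Why: Mitsunobu esterification: only the single primary alcohol is activated as the alkoxyphosphonium, and the carboxylic acid (pKa about 4.5) is ionised by the betaine far ahead of the three phenols (pKa about 10), so the carboxylate displaces at the CH2 carbon without protecting groups; the displacement is at a non-stereogenic carbon and the neutral conditions spare the benzylic ether.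

**Compound list**

1 | 3-(4-hydroxy-3-methoxyphenyl)propanoic acid (dihydroferulic acid) | COc1cc(CCC(=O)O)ccc1O | starting material
2 | pivaloyl chloride | CC(C)(C)C(=O)Cl | starting material
3 | (R)-4-benzyl-2-oxazolidinone | O=C1N[C@H](Cc2ccccc2)CO1 | starting material
4 | 3-(3-methoxy-4-pivaloyloxyphenyl)propanoic pivalic anhydride (formed in the flask) | COc1cc(CCC(=O)OC(=O)C(C)(C)C)ccc1OC(=O)C(C)(C)C | intermediate
5 | (R)-4-benzyl-3-[3-(3-methoxy-4-pivaloyloxyphenyl)propanoyl]oxazolidin-2-one | COc1cc(CCC(=O)N2[C@H](Cc3ccccc3)COC2=O)ccc1OC(=O)C(C)(C)C | intermediate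
6 | lithium (Z)-enolate of 5 (formed in the flask) | COc1cc(C/C=C(\O[Li])N2[C@H](Cc3ccccc3)COC2=O)ccc1OC(=O)C(C)(C)C | intermediate
7 | (2S,3S)-2,3-bis(3-methoxy-4-pivaloyloxybenzyl)-1,4-bis[(R)-4-benzyl-2-oxooxazolidin-3-yl]butane-1,4-dione | O=C([C@@H](Cc1ccc(OC(=O)C(C)(C)C)c(OC)c1)[C@H](Cc1ccc(OC(=O)C(C)(C)C)c(OC)c1)C(=O)N1[C@H](Cc2ccccc2)COC1=O)N1[C@H](Cc2ccccc2)COC1=O | intermediate
8 | (+)-secoisolariciresinol, (2S,3S)-2,3-bis(4-hydroxy-3-methoxybenzyl)butane-1,4-diol | OC[C@@H](Cc1ccc(O)c(OC)c1)[C@H](Cc1ccc(O)c(OC)c1)CO | intermediate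
9 | p-quinone methide from one guaiacyl ring of 8, benzylic carbon as exocyclic methine, both carbon stereocentres as in 8 (formed in the flask) | OC[C@@H](C=C1C=CC(=O)C(OC)=C1)[C@H](Cc1ccc(O)c(OC)c1)CO | intermediate
10 | (−)-lariciresinol, 4-[(2R,3S,4S)-4-(4-hydroxy-3-methoxybenzyl)-3-(hydroxymethyl)tetrahydrofuran-2-yl]-2-methoxyphenol | COc1cc(C[C@@H]2CO[C@@H](c3ccc(O)c(OC)c3)[C@@H]2CO)ccc1O | intermediate
11 | 4-hydroxybenzoic acid | O=C(O)c1ccc(O)cc1 | starting material
12 | agastinol, [(2R,3S,4S)-2-(4-hydroxy-3-methoxyphenyl)-4-(4-hydroxy-3-methoxybenzyl)tetrahydrofuran-3-yl]methyl 4-hydroxybenzoate | COc1cc(C[C@@H]2CO[C@@H](c3ccc(O)c(OC)c3)[C@@H]2COC(=O)c2ccc(O)cc2)ccc1O | target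

**Step count and risks**

Total step count: 5. Longest linear sequence: 5 steps (1 → 5 → 7 → 8 → 10 → 12); 2, 3 and 11 are bought.

Three steps most likely to fail:

**Step 4 (the proposed new step).**
- The buffered-quinone dehydrogenation of a free alkylguaiacol with capture by a δ-hydroxyl is untested.
- Compound 10 still has a hydroxyl within reach of its second benzyl group, so a second ring closure to (−)-pinoresinol competes. On statistics alone this caps 10 at about 50% of converted material, which is why the step is stopped near 60% conversion (expected about 45% of 10 and about 40% recovered 8).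
- Other risks are phenoxyl-radical coupling, and acid-induced rearrangement to the aryltetralin if the lutidine buffer is insufficient.
- Fallback (known chemistry; sets out from 5, comes back at 10): the benzylic oxygen is brought in by an aldol reaction instead of C–H oxidation. Evans alkylation of 5 with tert-butyl bromoacetate (NaN(SiMe3)2, THF, −78 °C) gives the (S)-configured succinate half-ester imide F1. LiBH4 reduction of the imide and acid lactonisation (p-TsOH) give the (S)-β-benzyl-γ-butyrolactone F2. Its lithium enolate (LiN(SiMe3)2, THF, −78 °C) adds to commercial vanillin acetate anti to the benzyl group to give the trans aldol lactone F3 as a mixture of carbinol epimers. LiAlH4 removes both aryl esters and opens the lactone to the triol 7-hydroxysecoisolariciresinol F4. A trace of camphorsulfonic acid in CH2Cl2 at 0 °C ionises the benzylic carbinol and the C9' hydroxyl closes the tetrahydrofuran to 10; both epimers converge on the 2,3-trans product.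

**Step 2.**
- The oxidative homocoupling may give a modest yield, some (R,S) dimer, or Claisen-type attack of the enolate on an aryl pivalate on warming.
- Fallback (sets out from 5, comes back at 8): the C8–C8' bond is made stepwise by lactone alkylation instead of dimerisation. Compound 5 is taken through imide F1 to lactone F2 as above. 4-Benzyloxy-3-methoxybenzyl bromide F5 is made from commercial 4-benzyloxy-3-methoxybenzyl alcohol with PBr3. Alkylation of the lithium enolate of F2 with F5 (LiN(SiMe3)2, THF, −78 °C) goes trans to the existing benzyl group and gives the (3S,4S)-dibenzyl lactone F6. LiAlH4 opens the lactone and removes the pivalate to give the mono-benzyl ether diol F7. Hydrogenolysis (H2, Pd/C, EtOAc) gives 8.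

**Step 5.**
- With three free phenols present, phenol O-alkylation or oligomer formation could erode the Mitsunobu chemoselectivity.
- Fallback (sets out from 10, comes back at 12): exhaustive acylation followed by selective de-acylation replaces the redox condensation. Compound 10 is acylated on all three hydroxyls with commercial 4-acetoxybenzoyl chloride (pyridine, cat. DMAP, CH2Cl2) to give the tris(4-acetoxybenzoate) F8. Methanolic NH3 at 0 °C then cleaves the five phenolic ester linkages (three aryl acetates, two aryl benzoates). The alkyl 4-hydroxybenzoate, deactivated further once its para-phenol is free, survives and 12 is obtained.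

**Further compounds**

F1 | step 4 | tert-butyl (3S)-3-{[(4R)-4-benzyl-2-oxooxazolidin-3-yl]carbonyl}-4-(3-methoxy-4-pivaloyloxyphenyl)butanoate | CC(C)(C)OC(=O)C[C@H](Cc1ccc(OC(=O)C(C)(C)C)c(OC)c1)C(=O)N1[C@H](Cc2ccccc2)COC1=O
F2 | step 4 | (4S)-4-(3-methoxy-4-pivaloyloxybenzyl)dihydrofuran-2(3H)-one | O=C1C[C@H](Cc2ccc(OC(=O)C(C)(C)C)c(OC)c2)CO1
F3 | step 4 | (3R,4S)-3-[(4-acetoxy-3-methoxyphenyl)(hydroxy)methyl]-4-(3-methoxy-4-pivaloyloxybenzyl)dihydrofuran-2(3H)-one, 3,4-trans, both carbinol epimers | O=C1OC[C@@H](Cc2ccc(OC(=O)C(C)(C)C)c(OC)c2)[C@@H]1C(O)c1ccc(OC(C)=O)c(OC)c1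
F4 | step 4 | (2S,3S)-2-[hydroxy(4-hydroxy-3-methoxyphenyl)methyl]-3-(4-hydroxy-3-methoxybenzyl)butane-1,4-diol (7-hydroxysecoisolariciresinol), both carbinol epimers | OC(c1ccc(O)c(OC)c1)[C@H](CO)[C@@H](CO)Cc1ccc(O)c(OC)c1
F5 | step 2 | 4-benzyloxy-3-methoxybenzyl bromide | COc1cc(CBr)ccc1OCc1ccccc1
F6 | step 2 | (3S,4S)-3-(4-benzyloxy-3-methoxybenzyl)-4-(3-methoxy-4-pivaloyloxybenzyl)dihydrofuran-2(3H)-one | O=C1OC[C@@H](Cc2ccc(OC(=O)C(C)(C)C)c(OC)c2)[C@@H]1Cc1ccc(OCc2ccccc2)c(OC)c1
F7 | step 2 | (2S,3S)-2-(4-benzyloxy-3-methoxybenzyl)-3-(4-hydroxy-3-methoxybenzyl)butane-1,4-diol | OC[C@@H](Cc1ccc(OCc2ccccc2)c(OC)c1)[C@H](Cc1ccc(O)c(OC)c1)CO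
F8 | step 5 | [(2R,3S,4S)-2-[4-(4-acetoxybenzoyloxy)-3-methoxyphenyl]-4-[4-(4-acetoxybenzoyloxy)-3-methoxybenzyl]tetrahydrofuran-3-yl]methyl 4-acetoxybenzoate | COc1cc(C[C@@H]2CO[C@@H](c3ccc(OC(=O)c4ccc(OC(C)=O)cc4)c(OC)c3)[C@@H]2COC(=O)c2ccc(OC(C)=O)cc2)ccc1OC(=O)c1ccc(OC(C)=O)cc1
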